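**Retrosynthetic overview**

1. Feature: every carbon of ring A from C5 to C8 bears oxygen (OH, OMe, OH, OMe), which maps onto the four carbons of a squarate, and C4, C3, C2 of ring C (OH, OH, aryl, all trans, 2R,3S,4R) are C3, C4, C5 of a D-gluco-configured 5-aryl glycal.
2. Last disconnection: six O-benzyl groups (hydrogenolysis). Before it, ring A is closed at C4a–C5 by thermal ring expansion of a 4-(glycal-1-yl)-4-methoxycyclobutenone (carbonyl C to C5, alpha C to C6, beta C to C7, carbinol C to C8).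
3. The cyclobutenone comes from a 1-lithio glycal (made from the stannane) and dimethyl squarate (C8–C8a bond), O-methylation, and exchange of the beta methoxy group for benzyloxy.
4. The glycal comes from a 5-C-aryl pyranosyl sulfone. Its C5 (flavan C2) is set by chelation-controlled reduction of the aryl ketone made from a D-glucose-derived xylo-pentodialdofuranose and the ring B Grignard reagent.
5. Ring order: ring B is bought as the aryl bromide, ring C is formed as the pyranose (step 7), ring A is formed last (step 17).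

Key step: step 17

Abbreviations: Ar = 3,4,5-tris(benzyloxy)phenyl; Gly = (2R,3S,4R)-3,4-bis(benzyloxy)-2-Ar-3,4-dihydro-2H-pyran-6-yl.
Assumption: the free sugar 11 is taken to react as its pyranose, because the chair with the C5 aryl group and all three oxygen substituents equatorial should be by far the most stable ring form.

**Route**

Step 1
Reactants: 1 5-bromo-1,2,3-trimethoxybenzene
Product: 2 5-bromobenzene-1,2,3-triol
Conditions: BBr3, CH2Cl2, −78 °C to rt; H2O
Reagents that add atoms: none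
Why: Lewis acid ether cleavage (BBr3 demethylation) replaces the three methyl ethers, which could not be removed later beside the ring A methoxy groups, by free phenols.

Step 2
Reactants: 2 5-bromobenzene-1,2,3-triol
Product: 3 5-bromo-1,2,3-tris(benzyloxy)benzene
Conditions: BnBr, K2CO3, DMF, 60 °C, N2
Reagents that add atoms: benzyl bromide, BrCc1ccccc1
Why: Williamson etherification of the three phenoxides gives the ring B donor with hydrogenolysable protecting groups.

Step 3
Reactants: 4 3-O-benzyl-1,2:5,6-di-O-isopropylidene-α-D-glucofuranose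
Product: 6 3-O-benzyl-1,2-O-isopropylidene-α-D-xylo-pentodialdo-1,4-furanose, via glucofuranose diol 5 (not isolated)
Conditions: H5IO6, EtOAc, rt
Reagents that add atoms: none
Why: periodic acid first hydrolyses the exocyclic 5,6-acetonide selectively and then cleaves the freed glycol (Malaprade oxidation), leaving the cis-fused 1,2-acetonide and the stereocentres C2, C3 and C4 untouched.

Step 4
Reactants: 3 5-bromo-1,2,3-tris(benzyloxy)benzene; 6 3-O-benzyl-1,2-O-isopropylidene-α-D-xylo-pentodialdo-1,4-furanose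
Product: 8 3-O-benzyl-1,2-O-isopropylidene-5-C-Ar-α-D-xylofuranose (both C5 epimers), via arylmagnesium bromide 7 (not isolated)
Conditions: Mg, I2 (cat.), THF, reflux; then 6, THF, −78 to 0 °C; aq. NH4Cl
Reagents that add atoms: none
Why: Grignard addition to the aldehyde forms the C5–aryl bond (flavan C2–C1'); chelation to the ring oxygen should favour the 5S epimer, but both epimers are carried on because the next step removes this centre.

Step 5
Reactants: 8 3-O-benzyl-1,2-O-isopropylidene-5-C-Ar-α-D-xylofuranose (both C5 epimers)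
Product: 9 3-O-benzyl-1,2-O-isopropylidene-5-C-Ar-α-D-xylo-pentofuranos-5-ulose (aryl ketone)
Conditions: Dess–Martin periodinane, CH2Cl2, rt
Reagents that add atoms: none
Why: Dess–Martin oxidation of the benzylic alcohol converges both epimers on one aryl ketone without touching the acetonide or the benzyl ethers.

Step 6
Reactants: 9 3-O-benzyl-1,2-O-isopropylidene-5-C-Ar-α-D-xylo-pentofuranos-5-ulose
Product: 10 (5R)-3-O-benzyl-1,2-O-isopropylidene-5-C-Ar-α-D-xylofuranose (D-gluco configuration at C5)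
Conditions: Zn(BH4)2, Et2O/CH2Cl2, −20 °C
Reagents that add atoms: none
Why: chelation-controlled hydride reduction (Cram cyclic model), in which zinc bridges the ketone oxygen and the furanose ring oxygen and hydride adds from the face flanked by H4 and not by C3, should give the 5R alcohol that becomes C2 of the flavan.

Step 7
Reactants: 10 (5R)-3-O-benzyl-1,2-O-isopropylidene-5-C-Ar-α-D-xylofuranose
Product: 11 (5R)-3-O-benzyl-5-C-Ar-D-xylopyranose (both anomers)
Conditions: CF3CO2H/H2O (4:1), 0 °C to rt, short contact time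
Reagents that add atoms: none
Why: acid hydrolysis of the 1,2-acetonide frees the reducing sugar, which should recyclise through O5 to the all-equatorial pyranose (ring C), while the C5 carbinol should not ionise because the oxygen on C4 destabilises a benzylic cation.

Step 8
Reactants: 11 (5R)-3-O-benzyl-5-C-Ar-D-xylopyranose
Product: 12 (5R)-1,2,4-tri-O-acetyl-3-O-benzyl-5-C-Ar-D-xylopyranose (both anomers)
Conditions: Ac2O, pyridine, DMAP (cat.), rt
Reagents that add atoms: acetic anhydride, CC(=O)OC(C)=O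
Why: peracetylation fixes the pyranose form and installs an anomeric leaving group together with a participating ester on O2.

Step 9
Reactants: 12 (5R)-1,2,4-tri-O-acetyl-3-O-benzyl-5-C-Ar-D-xylopyranose
Product: 13 phenyl (5R)-2,4-di-O-acetyl-3-O-benzyl-1-thio-5-C-Ar-β-D-xylopyranoside
Conditions: PhSH, BF3·OEt2, CH2Cl2, 0 °C to rt
Reagents that add atoms: thiophenol, Sc1ccccc1
Why: Lewis acid thioglycosidation through the C2 acetoxonium ion (neighbouring group participation) should give the 1,2-trans β-thioglycoside, whose anomeric centre is destroyed later.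

Step 10
Reactants: 13 phenyl (5R)-2,4-di-O-acetyl-3-O-benzyl-1-thio-5-C-Ar-β-D-xylopyranoside
Product: 14 phenyl (5R)-3-O-benzyl-1-thio-5-C-Ar-β-D-xylopyranoside
Conditions: NaOMe (cat.), MeOH/THF, rt
Reagents that add atoms: none
Why: Zemplén transesterification removes both acetates without touching the thioglycoside or the benzyl ethers.

Step 11
Reactants: 14 phenyl (5R)-3-O-benzyl-1-thio-5-C-Ar-β-D-xylopyranoside
Product: 15 phenyl (5R)-2,3,4-tri-O-benzyl-1-thio-5-C-Ar-β-D-xylopyranoside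
Conditions: NaH, BnBr, Bu4NI (cat.), DMF, 0 °C to rt
Reagents that add atoms: benzyl bromide, BrCc1ccccc1
Why: Williamson benzylation protects O4 (the later flavan C3 oxygen) and turns O2 into the benzyloxide leaving group needed for the glycal-forming elimination.

Step 12
Reactants: 15 phenyl (5R)-2,3,4-tri-O-benzyl-1-thio-5-C-Ar-β-D-xylopyranoside
Product: 17 (5R)-2,3,4-tri-O-benzyl-5-C-Ar-β-D-xylopyranosyl phenyl sulfone, via sulfoxide 16 (not isolated)
Conditions: mCPBA (2.5 equiv), CH2Cl2, 0 °C to rt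
Reagents that add atoms: 3-chloroperoxybenzoic acid, OOC(=O)c1cccc(Cl)c1
Why: peracid oxidation of the sulfide through the sulfoxide gives the sulfone, which acidifies H1, and the benzyl ethers and arenes should not be oxidised at this temperature.

Step 13
Reactants: 17 (5R)-2,3,4-tri-O-benzyl-5-C-Ar-β-D-xylopyranosyl phenyl sulfone
Product: 19 (2R,3S,4R)-3,4-bis(benzyloxy)-6-(phenylsulfonyl)-2-Ar-3,4-dihydro-2H-pyran, via lithiated sulfone 18 (not isolated)
Conditions: LiN(iPr)2, THF, −78 °C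
Reagents that add atoms: none
Why: deprotonation at C1 next to the sulfonyl group followed by E1cB loss of the C2 benzyloxide gives the 1-sulfonyl glycal, the known behaviour of 2-O-benzyl glycosyl phenyl sulfones.

Step 14
Reactants: 19 (2R,3S,4R)-3,4-bis(benzyloxy)-6-(phenylsulfonyl)-2-Ar-3,4-dihydro-2H-pyran
Product: 20 (2R,3S,4R)-3,4-bis(benzyloxy)-6-(tributylstannyl)-2-Ar-3,4-dihydro-2H-pyran
Conditions: Bu3SnH, AIBN (cat.), toluene, reflux
Reagents that add atoms: tributyltin hydride, CCCC[SnH](CCCC)CCCC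
Why: radical addition–elimination (the stannyl radical adds at C1 and the sulfonyl radical is expelled) replaces the vinylic sulfone by tin, the established route to 1-stannyl glycals, and it tolerates benzyl ethers.

Step 15
Reactants: 20 (2R,3S,4R)-3,4-bis(benzyloxy)-6-(tributylstannyl)-2-Ar-3,4-dihydro-2H-pyran; 21 dimethyl squarate
Product: 24 4-Gly-2,3,4-trimethoxycyclobut-2-en-1-one (both C4 epimers), via lithio glycal 22 (not isolated), via lithium alkoxide adduct 23 (not isolated)
Conditions: n-BuLi, THF, −78 °C; add to 21 (1.5 equiv), THF, −78 °C; MeOTf, −78 to 0 °C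
Reagents that add atoms: methyl trifluoromethanesulfonate, COS(=O)(=O)C(F)(F)F
Why: tin–lithium exchange gives the vinyllithium without touching the benzyl ethers, its 1,2-addition to one carbonyl group of the squarate forms the future C8–C8a bond, and O-methylation of the tertiary alkoxide installs the C8 methoxy group; the new carbinol centre forms as a mixture that does not matter.

Step 16
Reactants: 24 4-Gly-2,3,4-trimethoxycyclobut-2-en-1-one
Product: 25 3-(benzyloxy)-4-Gly-2,4-dimethoxycyclobut-2-en-1-one (both C4 epimers)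
Conditions: BnOH (20 equiv), NaH (0.2 equiv), 4 Å MS, THF, 0 °C to rt
Reagents that add atoms: benzyl alcohol, OCc1ccccc1
Why: Proposed new method: benzyloxide should add to the beta carbon (C3) of the vinylogous ester, the only electrophilic alkoxy-bearing carbon, to give a cyclobutanone enolate that expels methoxide (addition–elimination), with the excess of benzyl alcohol and the sieves that take up methanol driving the equilibrium, while the alpha methoxy carbon and the sp3 C4 methyl ether have no such pathway; the closest known reaction type is the base-catalysed transesterification of dialkyl squarates and the alkoxy exchange of beta-alkoxy enones.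

Step 17
Reactants: 25 3-(benzyloxy)-4-Gly-2,4-dimethoxycyclobut-2-en-1-one
Product: 28 (2R,3S,4R)-3,4,7-tris(benzyloxy)-6,8-dimethoxy-2-Ar-3,4-dihydro-2H-chromen-5-ol, via dienylketene 26 (not isolated), via cyclohexadienone 27 (not isolated)
Conditions: toluene (0.01 M, degassed), 110 °C
Reagents that add atoms: none
Why: Heating opens the cyclobutenone by conrotatory 4π electrocyclic cleavage of the bond between the carbonyl carbon and the carbinol carbon to give dienylketene 26, whose ketene carbon bonds to C2 of the glycal alkene in a disrotatory 6π electrocyclisation to dienone 27, and loss of the C4a hydrogen by tautomerisation gives phenol 28. The closest known reaction type is the Moore rearrangement of 4-alkenyl-4-alkoxycyclobutenones made from squarates, cyclic enol ether substituents included. Ring A is the only ring closed, by 6π electrocyclic closure that forms the C4a–C5 bond. No stereocentre is formed (the sp3 C4a of 27 is lost on aromatisation), both carbinol epimers of 25 converge, and the C2, C3, C4 triad from the sugar should not be touched by neutral thermolysis. The step needs the glycal alkene to rotate inward, cis to the ketene, and the donor methoxy group on the carbinol carbon secures this by rotating outward (torquoselectivity). The oxygen pattern is fixed by the atom mapping: carbonyl carbon to C5–OH, alpha carbon to C6–OMe, beta carbon to C7–OBn, carbinol carbon to C8–OMe bonded to C8a.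

Step 18
Reactants: 28 (2R,3S,4R)-3,4,7-tris(benzyloxy)-6,8-dimethoxy-2-Ar-3,4-dihydro-2H-chromen-5-ol
Product: 29 (2R,3S,4R)-6,8-dimethoxy-2-(3,4,5-trihydroxyphenyl)-3,4-dihydro-2H-chromene-3,4,5,7-tetrol
Conditions: H2 (1 atm), Pd(OH)2/C, THF/MeOH, rt; filtration under argon
Reagents that add atoms: none
Why: neutral catalytic hydrogenolysis cleaves the six O–CH2Ph bonds, which should react faster than the ring C benzylic C–O bonds because the fully substituted ring A adsorbs poorly on palladium, and no stereocentre is touched.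

**Compound list**

1 | 5-bromo-1,2,3-trimethoxybenzene | COc1cc(Br)cc(OC)c1OC | starting material
2 | 5-bromobenzene-1,2,3-triol | Oc1cc(Br)cc(O)c1O | intermediate
3 | 5-bromo-1,2,3-tris(benzyloxy)benzene | Brc1cc(OCc2ccccc2)c(OCc2ccccc2)c(OCc2ccccc2)c1 | intermediate
4 | 3-O-benzyl-1,2:5,6-di-O-isopropylidene-α-D-glucofuranose | CC1(C)OC[C@@H](O1)[C@H]1O[C@@H]2OC(C)(C)O[C@@H]2[C@H]1OCc1ccccc1 | starting material
5 | 3-O-benzyl-1,2-O-isopropylidene-α-D-glucofuranose (not isolated) | OC[C@@H](O)[C@H]1O[C@@H]2OC(C)(C)O[C@@H]2[C@H]1OCc1ccccc1 | intermediate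
6 | 3-O-benzyl-1,2-O-isopropylidene-α-D-xylo-pentodialdo-1,4-furanose | O=C[C@H]1O[C@@H]2OC(C)(C)O[C@@H]2[C@H]1OCc1ccccc1 | intermediate
7 | [3,4,5-tris(benzyloxy)phenyl]magnesium bromide (not isolated) | Br[Mg]c1cc(OCc2ccccc2)c(OCc2ccccc2)c(OCc2ccccc2)c1 | intermediate
8 | 3-O-benzyl-1,2-O-isopropylidene-5-C-Ar-α-D-xylofuranose, both C5 epimers | OC(c1cc(OCc2ccccc2)c(OCc2ccccc2)c(OCc2ccccc2)c1)[C@H]1O[C@@H]2OC(C)(C)O[C@@H]2[C@H]1OCc1ccccc1 | intermediate
9 | 3-O-benzyl-1,2-O-isopropylidene-5-C-Ar-α-D-xylo-pentofuranos-5-ulose | O=C(c1cc(OCc2ccccc2)c(OCc2ccccc2)c(OCc2ccccc2)c1)[C@H]1O[C@@H]2OC(C)(C)O[C@@H]2[C@H]1OCc1ccccc1 | intermediate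
10 | (5R)-3-O-benzyl-1,2-O-isopropylidene-5-C-Ar-α-D-xylofuranose | O[C@H](c1cc(OCc2ccccc2)c(OCc2ccccc2)c(OCc2ccccc2)c1)[C@H]1O[C@@H]2OC(C)(C)O[C@@H]2[C@H]1OCc1ccccc1 | intermediate
11 | (5R)-3-O-benzyl-5-C-Ar-D-xylopyranose, both anomers | OC1[C@H](O)[C@@H](OCc2ccccc2)[C@H](O)[C@@H](c2cc(OCc3ccccc3)c(OCc3ccccc3)c(OCc3ccccc3)c2)O1 | intermediate
12 | (5R)-1,2,4-tri-O-acetyl-3-O-benzyl-5-C-Ar-D-xylopyranose, both anomers | CC(=O)OC1[C@H](OC(C)=O)[C@@H](OCc2ccccc2)[C@H](OC(C)=O)[C@@H](c2cc(OCc3ccccc3)c(OCc3ccccc3)c(OCc3ccccc3)c2)O1 | intermediate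
13 | phenyl (5R)-2,4-di-O-acetyl-3-O-benzyl-1-thio-5-C-Ar-β-D-xylopyranoside | c1ccccc1S[C@H]1[C@H](OC(C)=O)[C@@H](OCc2ccccc2)[C@H](OC(C)=O)[C@@H](c2cc(OCc3ccccc3)c(OCc3ccccc3)c(OCc3ccccc3)c2)O1 | intermediate
14 | phenyl (5R)-3-O-benzyl-1-thio-5-C-Ar-β-D-xylopyranoside | c1ccccc1S[C@H]1[C@H](O)[C@@H](OCc2ccccc2)[C@H](O)[C@@H](c2cc(OCc3ccccc3)c(OCc3ccccc3)c(OCc3ccccc3)c2)O1 | intermediate
15 | phenyl (5R)-2,3,4-tri-O-benzyl-1-thio-5-C-Ar-β-D-xylopyranoside | c1ccccc1S[C@H]1[C@H](OCc2ccccc2)[C@@H](OCc2ccccc2)[C@H](OCc2ccccc2)[C@@H](c2cc(OCc3ccccc3)c(OCc3ccccc3)c(OCc3ccccc3)c2)O1 | intermediate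
16 | S-oxide of 15, glycosyl phenyl sulfoxide (not isolated) | O=S(c1ccccc1)[C@H]1[C@H](OCc2ccccc2)[C@@H](OCc2ccccc2)[C@H](OCc2ccccc2)[C@@H](c2cc(OCc3ccccc3)c(OCc3ccccc3)c(OCc3ccccc3)c2)O1 | intermediate
17 | (5R)-2,3,4-tri-O-benzyl-5-C-Ar-β-D-xylopyranosyl phenyl sulfone | O=S(=O)(c1ccccc1)[C@H]1[C@H](OCc2ccccc2)[C@@H](OCc2ccccc2)[C@H](OCc2ccccc2)[C@@H](c2cc(OCc3ccccc3)c(OCc3ccccc3)c(OCc3ccccc3)c2)O1 | intermediate
18 | C1-lithio derivative of sulfone 17 (not isolated) | [Li]C1(S(=O)(=O)c2ccccc2)[C@H](OCc2ccccc2)[C@@H](OCc2ccccc2)[C@H](OCc2ccccc2)[C@@H](c2cc(OCc3ccccc3)c(OCc3ccccc3)c(OCc3ccccc3)c2)O1 | intermediate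
19 | (2R,3S,4R)-3,4-bis(benzyloxy)-6-(phenylsulfonyl)-2-Ar-3,4-dihydro-2H-pyran | O=S(=O)(c1ccccc1)C1=C[C@@H](OCc2ccccc2)[C@H](OCc2ccccc2)[C@@H](c2cc(OCc3ccccc3)c(OCc3ccccc3)c(OCc3ccccc3)c2)O1 | intermediate
20 | (2R,3S,4R)-3,4-bis(benzyloxy)-6-(tributylstannyl)-2-Ar-3,4-dihydro-2H-pyran | CCCC[Sn](CCCC)(CCCC)C1=C[C@@H](OCc2ccccc2)[C@H](OCc2ccccc2)[C@@H](c2cc(OCc3ccccc3)c(OCc3ccccc3)c(OCc3ccccc3)c2)O1 | intermediate
21 | dimethyl squarate (3,4-dimethoxycyclobut-3-ene-1,2-dione) | COC1=C(OC)C(=O)C1=O | starting material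
22 | (2R,3S,4R)-3,4-bis(benzyloxy)-6-lithio-2-Ar-3,4-dihydro-2H-pyran (not isolated) | [Li]C1=C[C@@H](OCc2ccccc2)[C@H](OCc2ccccc2)[C@@H](c2cc(OCc3ccccc3)c(OCc3ccccc3)c(OCc3ccccc3)c2)O1 | intermediate
23 | lithium 1-Gly-2,3-dimethoxy-4-oxocyclobut-2-en-1-olate (not isolated) | COC1=C(OC)C(O[Li])(C1=O)C1=C[C@@H](OCc2ccccc2)[C@H](OCc2ccccc2)[C@@H](c2cc(OCc3ccccc3)c(OCc3ccccc3)c(OCc3ccccc3)c2)O1 | intermediate
24 | 4-Gly-2,3,4-trimethoxycyclobut-2-en-1-one, both C4 epimers | COC1=C(OC)C(OC)(C1=O)C1=C[C@@H](OCc2ccccc2)[C@H](OCc2ccccc2)[C@@H](c2cc(OCc3ccccc3)c(OCc3ccccc3)c(OCc3ccccc3)c2)O1 | intermediate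
25 | 3-(benzyloxy)-4-Gly-2,4-dimethoxycyclobut-2-en-1-one, both C4 epimers | COC1=C(OCc2ccccc2)C(OC)(C1=O)C1=C[C@@H](OCc2ccccc2)[C@H](OCc2ccccc2)[C@@H](c2cc(OCc3ccccc3)c(OCc3ccccc3)c(OCc3ccccc3)c2)O1 | intermediate
26 | dienylketene, 3-(benzyloxy)-4-Gly-2,4-dimethoxybuta-1,3-dien-1-one with Gly cis to the ketene carbon (not isolated) | O=C=C(OC)/C(OCc1ccccc1)=C(/OC)C1=C[C@@H](OCc2ccccc2)[C@H](OCc2ccccc2)[C@@H](c2cc(OCc3ccccc3)c(OCc3ccccc3)c(OCc3ccccc3)c2)O1 | intermediate
27 | (2R,3S,4R)-3,4,7-tris(benzyloxy)-6,8-dimethoxy-2-Ar-2,3,4,4a-tetrahydro-5H-chromen-5-one (not isolated) | COC1=C(OCc3ccccc3)C(OC)=C2C(C1=O)[C@@H](OCc3ccccc3)[C@H](OCc3ccccc3)[C@@H](c3cc(OCc4ccccc4)c(OCc4ccccc4)c(OCc4ccccc4)c3)O2 | intermediate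
28 | (2R,3S,4R)-3,4,7-tris(benzyloxy)-6,8-dimethoxy-2-Ar-3,4-dihydro-2H-chromen-5-ol | COc1c(OCc3ccccc3)c(OC)c2c(c1O)[C@@H](OCc3ccccc3)[C@H](OCc3ccccc3)[C@@H](c3cc(OCc4ccccc4)c(OCc4ccccc4)c(OCc4ccccc4)c3)O2 | intermediate
29 | (2R,3S,4R)-6,8-dimethoxy-2-(3,4,5-trihydroxyphenyl)-3,4-dihydro-2H-chromene-3,4,5,7-tetrol | COc1c(O)c(OC)c2c(c1O)[C@@H](O)[C@H](O)[C@@H](c1cc(O)c(O)c(O)c1)O2 | target

**Step count**

Total: 18 steps. Longest linear sequence: 17 steps (steps 1, 2 and 4 to 18, from 1); the sugar branch from 4 is 16 steps (steps 3 to 18).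

**Steps most likely to fail**

1. Step 16 (proposed new method). What may go wrong: the alkoxy exchange may stall at an equilibrium mixture, or benzyloxide may attack the carbonyl group and cleave the four-membered ring. Fallback with known chemistry, from 20 back to 25: 20 is lithiated as in step 15 and the lithio glycal 22 is added at −78 °C to the mixed squarate 3-(benzyloxy)-4-methoxycyclobut-3-ene-1,2-dione F1, which is made from 21 by exchange of one methoxy group with one equivalent of benzyl alcohol (cat. Et3N) and separated from the statistical mixture. Aqueous quench should give two regioisomeric carbinols with no regiocontrol expected: 3-(benzyloxy)-4-Gly-4-hydroxy-2-methoxycyclobut-2-en-1-one F2 (addition at the carbonyl group next to the benzyloxy-bearing carbon) and 2-(benzyloxy)-4-Gly-4-hydroxy-3-methoxycyclobut-2-en-1-one F3. They are separated by chromatography and F2 is O-methylated (MeI, Ag2O, K2CO3, MeCN) to 25. About half of the glycal is lost, but every operation is standard squarate chemistry.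

2. Step 17 (key step). What may go wrong: once the C5 phenol is free, benzyl alcohol may be lost thermally from C4 through an ortho-quinone methide, which would scramble C4 or destroy the product. Fallback, from 25 back to 28: the thermolysis is run in the presence of N,O-bis(trimethylsilyl)acetamide, so that the phenol is captured as it forms as (2R,3S,4R)-3,4,7-tris(benzyloxy)-6,8-dimethoxy-2-Ar-5-(trimethylsilyloxy)-3,4-dihydro-2H-chromene F4, which has no free ortho hydroxyl group and cannot form the quinone methide. F4 is isolated and cleaved to 28 with K2CO3 in MeOH at 0 °C.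

3. Step 18. What may go wrong: hydrogenolytic cleavage of the benzylic C4–O bond of ring C may compete with the six O–CH2Ph cleavages. Fallback, from 28 back to 29: the C5 phenol is first acetylated (Ac2O, pyridine, DMAP) to (2R,3S,4R)-3,4,7-tris(benzyloxy)-6,8-dimethoxy-2-Ar-3,4-dihydro-2H-chromen-5-yl acetate F5, which lowers the electron density of ring A next to C4 and removes the hydrogen-bond donor to the C4 oxygen. Hydrogenolysis (H2, Pd(OH)2/C, THF/MeOH) then gives (2R,3S,4R)-3,4,7-trihydroxy-6,8-dimethoxy-2-(3,4,5-trihydroxyphenyl)-3,4-dihydro-2H-chromen-5-yl acetate F6, and the acetate is removed with N2H4·H2O in MeOH/THF at 0 °C under argon to give 29.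

**Further compounds**

F1 | step 16 | 3-(benzyloxy)-4-methoxycyclobut-3-ene-1,2-dione | COC1=C(OCc2ccccc2)C(=O)C1=O
F2 | step 16 | 3-(benzyloxy)-4-Gly-4-hydroxy-2-methoxycyclobut-2-en-1-one | COC1=C(OCc2ccccc2)C(O)(C1=O)C1=C[C@@H](OCc2ccccc2)[C@H](OCc2ccccc2)[C@@H](c2cc(OCc3ccccc3)c(OCc3ccccc3)c(OCc3ccccc3)c2)O1
F3 | step 16 | 2-(benzyloxy)-4-Gly-4-hydroxy-3-methoxycyclobut-2-en-1-one | COC1=C(OCc2ccccc2)C(=O)C1(O)C1=C[C@@H](OCc2ccccc2)[C@H](OCc2ccccc2)[C@@H](c2cc(OCc3ccccc3)c(OCc3ccccc3)c(OCc3ccccc3)c2)O1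
F4 | step 17 | (2R,3S,4R)-3,4,7-tris(benzyloxy)-6,8-dimethoxy-2-Ar-5-(trimethylsilyloxy)-3,4-dihydro-2H-chromene | COc1c(OCc3ccccc3)c(OC)c2c(c1O[Si](C)(C)C)[C@@H](OCc3ccccc3)[C@H](OCc3ccccc3)[C@@H](c3cc(OCc4ccccc4)c(OCc4ccccc4)c(OCc4ccccc4)c3)O2
F5 | step 18 | (2R,3S,4R)-3,4,7-tris(benzyloxy)-6,8-dimethoxy-2-Ar-3,4-dihydro-2H-chromen-5-yl acetate | COc1c(OCc3ccccc3)c(OC)c2c(c1OC(C)=O)[C@@H](OCc3ccccc3)[C@H](OCc3ccccc3)[C@@H](c3cc(OCc4ccccc4)c(OCc4ccccc4)c(OCc4ccccc4)c3)O2
F6 | step 18 | (2R,3S,4R)-3,4,7-trihydroxy-6,8-dimethoxy-2-(3,4,5-trihydroxyphenyl)-3,4-dihydro-2H-chromen-5-yl acetate | COc1c(O)c(OC)c2c(c1OC(C)=O)[C@@H](O)[C@H](O)[C@@H](c1cc(O)c(O)c(O)c1)O2
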